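## The problem

The target is a symmetrical diester. Two identical (4S,4aR,6S,7R,7aS)-2,4,7-trimethyl-octahydro-1H-cyclopenta[c]pyridin-6-ol units acylate the two ends of (2E,6E)-2,6-dimethylocta-2,6-dienedioic acid. The work therefore reduces to one bicyclic amino alcohol and one C10 diacid.

Each unit is a cyclopentane (ring A: C4a, C5, C6, C7, C7a) cis-fused to an N-methylpiperidine (ring B: C1, N2, C3, C4, C4a, C7a). It carries five contiguous stereocentres. H4, H4a and H7a lie on one face, and the C6 oxygen and the C7 methyl lie on that same convex face.

C4a can control C7a through the ring fusion. The folded bicycle should then steer a hydride at C6 to the convex face, and C7 can equilibrate next to a C6 carbonyl so that its methyl ends trans to C1. C4 is the exception: ring A does not control it, so it has to be fixed relative to C4a (cis) inside ring B.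

The two (E)-trisubstituted enoates are Michael acceptors and are sensitive to hydride, so the diacid should enter last and under neutral conditions. The basic tertiary amine is best masked as a carbamate until the end.

The feature that opens the key step is that, in a monocyclic precursor with a C6 ketone and an N2–C1 enecarbamate, C7 and C7a are both nucleophilic carbons. They sit 1,5 to each other across C6–C5–C4a. Removing two electrons should join them, close ring A, and leave C6 as the ketone and C1 as a reducible N-acyl aminal.

## Retrosynthesis

**Ester bonds.** The two C6–O ester bonds of 24 are cut to give two molecules of alcohol 19 and diacid 23. Acylation with retention would need the (6S)-alcohol, but hydride reduction of the ring-A ketone is expected to give the (6R)-epimer. Cutting with inversion matches what the reduction delivers and halves the problem. The forward step must invert a hindered cyclopentanol twice, without elimination and without touching the enoates.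

**Diacid.** Diacid 23 is traced through dialdehyde 22 and diol 21 to geraniol 20. No C–C bond is cut. Geraniol already holds the C10 skeleton and the (E)-olefin, whereas two olefinations would have to create both. The forward sequence needs an allylic oxidation that picks the (E)-methyl of the distal olefin, and then two oxidations that keep the geometry.

**Functional groups of 19.** Alcohol 19 is traced to ketone carbamate 18 and on to methoxy aminal 17. The N-methyl becomes a methyl carbamate and the carbinol becomes the C6 ketone, so that one hydride reagent regenerates both. The C1 methylene becomes an aminal. The carbamate is also the group that makes N2–C1=C7a an electron-rich olefin one stage earlier. The forward steps need hydride attack at C6 from the convex face.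

**Key disconnection.** The C7–C7a bond of 17 is cut to give silyl enol ether 16. Cuts at C4–C4a or through the ketone carbon would leave a ring-A fragment that still carries two or three stereocentres. This cut removes ring A and the C7 and C7a stereocentres at once. It leaves monocyclic ring B with only C4 and C4a defined. Both carbons are nucleophilic, so the forward step must be an oxidation. It has to bond C7 to C7a and not to C1, and it has to give the cis fusion.

**Enol ether.** Enol ether 16 is traced to vinyl ketone 15, and 15 to ester 12 and vinylmagnesium bromide 13 (C6–C7 bond, through amide 14). An ethyl ketone flanked by two methylenes could not be enolised towards C7 selectively. Conjugate hydrosilylation of 15 fixes the position of the enol ether by the position of the vinyl group.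

**Enecarbamate.** The C1=C7a double bond of 12 is traced to the lactam carbonyl of 10, through hemiaminal 11. This places the olefin on the C1 side without ambiguity. α-Oxidation of a saturated piperidine carbamate would have to choose between C1 and C3.

**C4a stereocentre.** Lactam 10 is traced to unsaturated lactam 9 by removing H2 across C4a–C7a. C4a is then set from C4 by hydrogenation anti to the neighbouring methyl. Conjugate addition of the side chain to a lactam lacking it would put the new group trans to the methyl, which is the wrong isomer.

**Side chain.** The C4a–C5 bond of 9 is cut to enol triflate 7 and zinc reagent 8, and 7 is traced to dione 6. The cross-coupling must leave the C5-methyl stereocentre alone.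

**Ring B.** Dione 6 is cut at C4a–C7a and N2–C1 to carbamate acid 3 and Meldrum's acid 4. Acid 3 comes from (R)-amino acid 1 and methyl chloroformate 2. The single stereocentre of 1 becomes C4, and the carbon of 2 ends as the N-methyl group. A dearomative entry to ring B would be shorter. It was set aside because it needs an enantioselective addition and a site-selective partial reduction for which no reliable precedent exists.

## Roads not taken

**Alternative 1:** conjugate methylation–Mannich coupling on a ring-A cyclopentenone.
- **Cut:** the C7 methyl and the C7a–C1 bond are removed from a ring-A cyclopentanone.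
- **Forward key step:** Me2CuLi adds to silyloxycyclopentenone A2 anti to the silyloxy group. The enolate is trapped by methyleneiminium salt A3 trans to the new methyl, giving A1.
- **Merits:** three contiguous ring-A stereocentres (C6, C7, C7a) arise from one resolved centre in one step. All reaction types are established on cyclopentenones. The C6 oxygen is present from the start.
- **Weak points:** A1 is a β-amino ketone and a β-silyloxy ketone at once, so retro-Mannich cleavage and β-elimination threaten it. Its carbonyl sits at C4a, not C6, so ring B still has to be built on it (C4–C4a bond, C4 stereocentre, removal of the carbonyl). The C6 oxygen must be carried protected and still arrives with the configuration that has to be inverted.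
- **Comparison:** in the reliability of its key event this road is better than the chosen one, which rests on an untested electrode reaction. The chosen plan sets against it that ring B, with C4 and C4a, is complete before ring A is touched. Ring closure delivers the C6 ketone and the C1 handle together without an oxygen protecting group, and ring B needs only two reductions afterwards.

**Alternative 2:** reductive Heck closure of ring B.
- **Cut:** the C4–C4a bond of ring B.
- **Forward key step:** zerovalent palladium from Pd(OAc)2 and PPh3 inserts into the vinyl bromide of enone A5. The vinylpalladium adds 6-exo to C4a, and HCO2Na reduces the palladium enolate to give A4.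
- **Merits:** the closure is a known reductive Heck reaction. The cis fusion follows from the short tether. The N-methyl group is in place, so no carbamate has to be reduced.
- **Weak points:** A5 already needs C7 and C7a trans on a cyclopentenone, which is most of the work of Alternative 1. C4 is not set by the cyclisation and needs a later face-selective hydrogenation of the exocyclic methylene of A4. A basic 2-bromoallyl amine is a delicate palladium substrate.
- **Comparison:** the ring-closing step is better precedented than the anodic coupling, and this must be conceded. The chosen plan answers with C4 fixed from the chiral pool before any ring fusion, with no late olefin hydrogenation, and with a ring-A closure that also installs the C6 carbonyl.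

**Alternative 3:** Pauson–Khand bicyclisation of a nitrogen-tethered enyne.
- **Cut:** C4a–C7a, C5–C6 and C6–C7 are removed at once.
- **Forward key step:** Co2(CO)8 complexes the terminal alkyne of enyne A7. The (E)-butenyl group and CO insert to give enone A6 with both rings formed.
- **Merits:** this road has the highest gain in complexity per step of the four. A7 is acyclic with one stereocentre. The (E)-olefin geometry becomes the trans relation of the C7 methyl and C1.
- **Weak points:** 1,2-disubstituted internal olefins are reluctant Pauson–Khand partners. The only control over C7a is 1,3-induction from the propargylic C4 methyl across the forming piperidine. C4a stays sp2 in A6 and needs a further face-selective reduction of a hindered enone.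
- **Comparison:** on step count this road is shorter than the chosen one, and it uses a known reaction. The chosen plan offers stereocontrol that does not rest on remote induction: C4a from hydrogenation next to C4, C7a from the geometry of the tether, and C7 by equilibration.

Key step: step 9

Remark on the chemistry: C1 of 17 and the carbinol carbon of 11 form as epimer mixtures and are left undefined because both centres are removed in the next operation; 8 and 13 are assumed to be used as purchased THF solutions.

## Route

Step 1
Reactants: 1 (2R)-3-amino-2-methylpropanoic acid; 2 methyl chloroformate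
Product: 3 (2R)-3-[(methoxycarbonyl)amino]-2-methylpropanoic acid
Conditions: NaOH (aq), THF, 0 °C to rt; then HCl (aq) to pH 2
Reagents that add atoms: none
Why: Schotten–Baumann N-acylation of the amine by the chloroformate; the stereocentre is not touched because the carboxylate cannot be enolised under these conditions.

Step 2
Reactants: 3 (2R)-3-[(methoxycarbonyl)amino]-2-methylpropanoic acid; 4 2,2-dimethyl-1,3-dioxane-4,6-dione (Meldrum's acid)
Product: 6 methyl (5R)-5-methyl-2,4-dioxopiperidine-1-carboxylate, via acyl Meldrum's acid 5 (not isolated)
Conditions: EDC·HCl, DMAP, CH2Cl2, 0 °C to rt; KHSO4 (aq) wash; then EtOAc, reflux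
Reagents that add atoms: none
Why: Carbodiimide C-acylation of Meldrum's acid, then thermal loss of acetone and CO2 to an acylketene that the carbamate N–H captures; this is the standard piperidine-2,4-dione synthesis from N-protected β-amino acids. The C5 stereocentre should survive because the far more acidic C3 methylene is the position that enolises.

Step 3
Reactants: 6 methyl (5R)-5-methyl-2,4-dioxopiperidine-1-carboxylate
Product: 7 methyl (5R)-5-methyl-2-oxo-4-[(trifluoromethanesulfonyl)oxy]-5,6-dihydropyridine-1(2H)-carboxylate
Conditions: Tf2O, iPr2NEt, CH2Cl2, −78 °C to 0 °C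
Reagents that add atoms: trifluoromethanesulfonic anhydride, O=S(=O)(OS(=O)(=O)C(F)(F)F)C(F)(F)F
Why: Enol triflate formation by O-sulfonylation of the 1,3-dicarbonyl enolate, which forms towards C3 between the two carbonyls, so the olefin is placed at C3=C4 and C5 is untouched.

Step 4
Reactants: 7 methyl (5R)-5-methyl-2-oxo-4-[(trifluoromethanesulfonyl)oxy]-5,6-dihydropyridine-1(2H)-carboxylate; 8 bromo(2-ethoxy-2-oxoethyl)zinc
Product: 9 methyl (5S)-4-(2-ethoxy-2-oxoethyl)-5-methyl-2-oxo-5,6-dihydropyridine-1(2H)-carboxylate
Conditions: Pd(PPh3)4 (5 mol%), THF, rt to 50 °C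
Reagents that add atoms: none
Why: Negishi cross-coupling of an enol triflate with a Reformatsky reagent; oxidative addition into the vinylogous acyl triflate is easy and the zinc enolate is mild enough to leave the imide alone. The descriptor at C5 changes only because the substituent priorities change.

Step 5
Reactants: 9 methyl (5S)-4-(2-ethoxy-2-oxoethyl)-5-methyl-2-oxo-5,6-dihydropyridine-1(2H)-carboxylate
Product: 10 methyl (4R,5S)-4-(2-ethoxy-2-oxoethyl)-5-methyl-2-oxopiperidine-1-carboxylate
Conditions: H2 (1 atm), Pd/C, EtOAc, rt
Reagents that add atoms: none
Why: Heterogeneous catalytic hydrogenation of the trisubstituted unsaturated lactam. Allylic 1,2-strain with the C4 side chain should hold the C5 methyl pseudoaxial, so hydrogen adds to the opposite face and the new C4 centre carries its side chain cis to the methyl.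

Step 6
Reactants: 10 methyl (4R,5S)-4-(2-ethoxy-2-oxoethyl)-5-methyl-2-oxopiperidine-1-carboxylate
Product: 12 methyl (3S,4R)-4-(2-ethoxy-2-oxoethyl)-3-methyl-3,4-dihydro-2H-pyridine-1-carboxylate, via hemiaminal alkoxide 11 (not isolated)
Conditions: LiEt3BH, THF, −78 °C; then (CF3CO)2O, iPr2NEt, DMAP (cat.), −78 °C to rt
Reagents that add atoms: none
Why: Partial reduction of an N-acyl lactam followed by trifluoroacetylation and elimination, the standard lactam-to-enecarbamate sequence. At −78 °C the imide-type ring carbonyl should be far more electrophilic than the ester or the carbamate.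

Step 7
Reactants: 12 methyl (3S,4R)-4-(2-ethoxy-2-oxoethyl)-3-methyl-3,4-dihydro-2H-pyridine-1-carboxylate; 13 vinylmagnesium bromide
Product: 15 methyl (3S,4R)-3-methyl-4-(2-oxobut-3-en-1-yl)-3,4-dihydro-2H-pyridine-1-carboxylate, via Weinreb amide 14 (not isolated)
Conditions: MeNH(OMe)·HCl, iPrMgCl, THF, −20 °C; then 13, −20 °C to 0 °C; cold citric acid (aq) quench
Reagents that add atoms: N,O-dimethylhydroxylamine hydrochloride, CNOC.Cl (its atoms stay only in intermediate 14)
Why: Weinreb ketone synthesis run in one flask: the chloromagnesium amide converts the ester into the N-methoxy-N-methylamide, whose chelated tetrahedral adduct with the vinyl Grignard reagent stops at the ketone. The cold acidic quench protonates the released amine before it can add to the enone.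

Step 8
Reactants: 15 methyl (3S,4R)-3-methyl-4-(2-oxobut-3-en-1-yl)-3,4-dihydro-2H-pyridine-1-carboxylate
Product: 16 methyl (3S,4R)-3-methyl-4-[(2Z)-2-(triethylsilyloxy)but-2-en-1-yl]-3,4-dihydro-2H-pyridine-1-carboxylate
Conditions: Et3SiH, RhCl(PPh3)3 (1 mol%), THF, 50 °C
Reagents that add atoms: triethylsilane, CC[SiH](CC)CC
Why: Rhodium-catalysed conjugate (1,4-) hydrosilylation of an enone with a monohydrosilane; the enol ether can only form at C6=C7 and the s-cis enone should give mainly the Z isomer. No stereocentre is formed and the enecarbamate is not a hydrosilylation substrate under these conditions.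

Step 9
Reactants: 16 methyl (3S,4R)-3-methyl-4-[(2Z)-2-(triethylsilyloxy)but-2-en-1-yl]-3,4-dihydro-2H-pyridine-1-carboxylate
Product: 17 methyl (4S,4aR,7R,7aS)-1-methoxy-4,7-dimethyl-6-oxooctahydro-2H-cyclopenta[c]pyridine-2-carboxylate (both C1 epimers)
Conditions: undivided cell, reticulated vitreous carbon anode, Pt cathode, constant current, 2.2 F/mol, LiClO4 (0.1 M), 2,6-lutidine, MeOH/CH2Cl2 (1:4), rt; then K2CO3, MeOH, rt
Reagents that add atoms: methanol, CO
Why: Proposed new method: one-electron oxidation of either electron-rich olefin at the anode should give a radical cation whose β-carbon is attacked by the β-carbon of the other olefin, so either initiation forms the C7–C7a bond; a second electron transfer turns the C1 α-amido radical into an N-acyliminium ion that methanol traps, and methanol strips the silyl group from the C6 oxocarbenium ion to leave the ketone. The closest known reaction type is the anodic coupling of enol ether or silyl enol ether radical cations with tethered allylsilanes, enol ethers or furans in methanol buffered with 2,6-lutidine; an enecarbamate as the partner has not been shown. Ring A closes 5-exo-trig with respect to the C7a=C1 bond, with the enol ether double bond inside the new ring, which is the stereoelectronically demanding part of the step. C7a is set cis to H4a because the three-atom tether C5–C6–C7 can only reach the enecarbamate face on which C5 already sits. C7 is epimerisable next to the ketone and should settle in the K2CO3/MeOH treatment with its methyl trans to C1. C1 forms as a mixture, which does not matter because it becomes a methylene in step 10. The step needs bonding at C7a and not C1, which the polarisation of the enecarbamate secures, and it needs oxidation of the two olefins only, which their low oxidation potentials and the limit of about two faradays per mole secure.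

Step 10
Reactants: 17 methyl (4S,4aR,7R,7aS)-1-methoxy-4,7-dimethyl-6-oxooctahydro-2H-cyclopenta[c]pyridine-2-carboxylate (both C1 epimers)
Product: 18 methyl (4S,4aR,7R,7aS)-4,7-dimethyl-6-oxooctahydro-2H-cyclopenta[c]pyridine-2-carboxylate
Conditions: Et3SiH, BF3·OEt2, CH2Cl2, −78 °C to 0 °C
Reagents that add atoms: none
Why: Ionic reduction of an N-acyl N,O-acetal: BF3 ionises the methoxy group to the N-acyliminium ion and the silane delivers hydride, so both C1 epimers converge. A dialkyl ketone should not be reduced by this pair at low temperature.

Step 11
Reactants: 18 methyl (4S,4aR,7R,7aS)-4,7-dimethyl-6-oxooctahydro-2H-cyclopenta[c]pyridine-2-carboxylate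
Product: 19 (4S,4aR,6R,7R,7aS)-2,4,7-trimethyloctahydro-1H-cyclopenta[c]pyridin-6-ol
Conditions: LiAlH4, THF, 0 °C to reflux; then H2O, NaOH (aq)
Reagents that add atoms: none
Why: Hydride reduction of the ketone and of the methyl carbamate (to N-methyl) in one operation. Hydride should approach C6 from the convex face, away from ring B, so the hydroxyl ends on the concave face as the (6R)-epimer.

Step 12
Reactants: 20 geraniol
Product: 21 (2E,6E)-2,6-dimethylocta-2,6-diene-1,8-diol
Conditions: SeO2 (cat.), tBuOOH, CH2Cl2, rt
Reagents that add atoms: tert-butyl hydroperoxide, CC(C)(C)OO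
Why: SeO2-catalysed allylic oxidation (ene reaction then [2,3]-shift), which should choose the (E)-methyl of the distal trisubstituted olefin because the olefin next to the hydroxyl is deactivated. Any material oxidised further to the aldehyde converges in step 13.

Step 13
Reactants: 21 (2E,6E)-2,6-dimethylocta-2,6-diene-1,8-diol
Product: 22 (2E,6E)-2,6-dimethylocta-2,6-dienedial
Conditions: MnO2 (excess), CH2Cl2, rt
Reagents that add atoms: none
Why: MnO2 oxidation of both allylic alcohols to the enals; the reagent is selective for allylic positions and should keep the olefin geometry.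

Step 14
Reactants: 22 (2E,6E)-2,6-dimethylocta-2,6-dienedial
Product: 23 (2E,6E)-2,6-dimethylocta-2,6-dienedioic acid
Conditions: NaClO2, NaH2PO4, 2-methylbut-2-ene, tBuOH/H2O, rt
Reagents that add atoms: sodium chlorite, [Na+].[O-]Cl=O
Why: Pinnick oxidation of both enals to the acids; the scavenger olefin removes hypochlorous acid, so the trisubstituted olefins and their geometry should be kept.

Step 15
Reactants: 19 (4S,4aR,6R,7R,7aS)-2,4,7-trimethyloctahydro-1H-cyclopenta[c]pyridin-6-ol (2 equiv); 23 (2E,6E)-2,6-dimethylocta-2,6-dienedioic acid
Product: 24 bis[(4S,4aR,6S,7R,7aS)-2,4,7-trimethyloctahydro-1H-cyclopenta[c]pyridin-6-yl] (2E,6E)-2,6-dimethylocta-2,6-dienedioate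
Conditions: PPh3, DIAD, THF, 0 °C to rt
Reagents that add atoms: none
Why: Double Mitsunobu esterification: each carboxylate displaces an alkoxyphosphonium group at C6 with inversion, turning (6R) into the (6S) configuration of the target. The neutral conditions spare the enoates.

## Compound list

1 | (2R)-3-amino-2-methylpropanoic acid | C[C@H](CN)C(=O)O | starting material
2 | methyl chloroformate | COC(=O)Cl | starting material
3 | (2R)-3-[(methoxycarbonyl)amino]-2-methylpropanoic acid | C[C@H](CNC(=O)OC)C(=O)O | intermediate
4 | 2,2-dimethyl-1,3-dioxane-4,6-dione (Meldrum's acid) | CC1(C)OC(=O)CC(=O)O1 | starting material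
5 | methyl N-[(2R)-3-(2,2-dimethyl-4,6-dioxo-1,3-dioxan-5-yl)-2-methyl-3-oxopropyl]carbamate (acyl Meldrum's acid, not isolated) | C[C@H](CNC(=O)OC)C(=O)C1C(=O)OC(C)(C)OC1=O | intermediate
6 | methyl (5R)-5-methyl-2,4-dioxopiperidine-1-carboxylate | C[C@@H]1CN(C(=O)OC)C(=O)CC1=O | intermediate
7 | methyl (5R)-5-methyl-2-oxo-4-[(trifluoromethanesulfonyl)oxy]-5,6-dihydropyridine-1(2H)-carboxylate | C[C@@H]1CN(C(=O)OC)C(=O)C=C1OS(=O)(=O)C(F)(F)F | intermediate
8 | bromo(2-ethoxy-2-oxoethyl)zinc | CCOC(=O)C[Zn]Br | starting material
9 | methyl (5S)-4-(2-ethoxy-2-oxoethyl)-5-methyl-2-oxo-5,6-dihydropyridine-1(2H)-carboxylate | C[C@@H]1CN(C(=O)OC)C(=O)C=C1CC(=O)OCC | intermediate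
10 | methyl (4R,5S)-4-(2-ethoxy-2-oxoethyl)-5-methyl-2-oxopiperidine-1-carboxylate | CCOC(=O)C[C@H]1CC(=O)N(C(=O)OC)C[C@H]1C | intermediate
11 | lithium alkoxide of methyl (4R,5S)-4-(2-ethoxy-2-oxoethyl)-2-hydroxy-5-methylpiperidine-1-carboxylate (C2 epimers, not isolated) | CCOC(=O)C[C@H]1CC([O-])N(C(=O)OC)C[C@H]1C.[Li+] | intermediate
12 | methyl (3S,4R)-4-(2-ethoxy-2-oxoethyl)-3-methyl-3,4-dihydro-2H-pyridine-1-carboxylate | CCOC(=O)C[C@H]1C=CN(C(=O)OC)C[C@H]1C | intermediate
13 | vinylmagnesium bromide | C=C[Mg]Br | starting material
14 | methyl (3S,4R)-4-{2-[methoxy(methyl)amino]-2-oxoethyl}-3-methyl-3,4-dihydro-2H-pyridine-1-carboxylate (Weinreb amide, not isolated) | CON(C)C(=O)C[C@H]1C=CN(C(=O)OC)C[C@H]1C | intermediate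
15 | methyl (3S,4R)-3-methyl-4-(2-oxobut-3-en-1-yl)-3,4-dihydro-2H-pyridine-1-carboxylate | C=CC(=O)C[C@H]1C=CN(C(=O)OC)C[C@H]1C | intermediate
16 | methyl (3S,4R)-3-methyl-4-[(2Z)-2-(triethylsilyloxy)but-2-en-1-yl]-3,4-dihydro-2H-pyridine-1-carboxylate | C/C=C(/C[C@H]1C=CN(C(=O)OC)C[C@H]1C)O[Si](CC)(CC)CC | intermediate
17 | methyl (4S,4aR,7R,7aS)-1-methoxy-4,7-dimethyl-6-oxooctahydro-2H-cyclopenta[c]pyridine-2-carboxylate (C1 undefined) | O=C1C[C@H]2[C@H](C(OC)N(C(=O)OC)C[C@H]2C)[C@H]1C | intermediate
18 | methyl (4S,4aR,7R,7aS)-4,7-dimethyl-6-oxooctahydro-2H-cyclopenta[c]pyridine-2-carboxylate | O=C1C[C@H]2[C@H](CN(C(=O)OC)C[C@H]2C)[C@H]1C | intermediate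
19 | (4S,4aR,6R,7R,7aS)-2,4,7-trimethyloctahydro-1H-cyclopenta[c]pyridin-6-ol | O[C@@H]1C[C@H]2[C@H](CN(C)C[C@H]2C)[C@H]1C | intermediate
20 | geraniol, (2E)-3,7-dimethylocta-2,6-dien-1-ol | CC(C)=CCC/C(C)=C/CO | starting material
21 | (2E,6E)-2,6-dimethylocta-2,6-diene-1,8-diol | C/C(=C\CO)CC/C=C(\C)CO | intermediate
22 | (2E,6E)-2,6-dimethylocta-2,6-dienedial | C/C(=C\C=O)CC/C=C(\C)C=O | intermediate
23 | (2E,6E)-2,6-dimethylocta-2,6-dienedioic acid | C/C(=C\C(=O)O)CC/C=C(\C)C(=O)O | intermediate
24 | bis[(4S,4aR,6S,7R,7aS)-2,4,7-trimethyloctahydro-1H-cyclopenta[c]pyridin-6-yl] (2E,6E)-2,6-dimethylocta-2,6-dienedioate | C/C(=C\C(=O)O[C@H]1C[C@H]2[C@H](CN(C)C[C@H]2C)[C@H]1C)CC/C=C(\C)C(=O)O[C@H]1C[C@H]2[C@H](CN(C)C[C@H]2C)[C@H]1C | target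

## Step count and risks

Total step count: 15. Longest linear sequence: 12 steps (steps 1 to 11 and step 15); steps 12 to 14 form the diacid branch.

**Step 9 (key step, proposed new method).**
- **What may go wrong:** closure may be slow, because the enol ether carbon C6 lies inside the forming five-membered ring and overlap between C7 and C7a is strained. Methanol could then capture the radical cation before the C–C bond forms, or the enol ether could be solvolysed.
- **Fallback (known chemistry), from 12 back to 18:** ester 12 is converted into Weinreb amide 14, this time isolated. Acylation of the lithium enolate of tert-butyl propanoate with 14 gives tert-butyl 4-[(3S,4R)-1-(methoxycarbonyl)-3-methyl-1,2,3,4-tetrahydropyridin-4-yl]-2-methyl-3-oxobutanoate F1. Mn(OAc)3 and Cu(OAc)2 in acetic acid generate the electrophilic C7 radical of this β-keto ester, which closes ring A onto C7a; oxidation of the C1 radical and capture by acetate give 7-tert-butyl 2-methyl (4S,4aR,7aS)-1-acetoxy-4,7-dimethyl-6-oxooctahydro-2H-cyclopenta[c]pyridine-2,7-dicarboxylate F2. Et3SiH in CF3CO2H reduces the acetoxy aminal and cleaves the tert-butyl ester to (4S,4aR,7aS)-2-(methoxycarbonyl)-4,7-dimethyl-6-oxooctahydro-1H-cyclopenta[c]pyridine-7-carboxylic acid F3, which loses CO2 on warming to give 18.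

**Step 4.**
- **What may go wrong:** the zinc enolate may deprotonate the acidic methylene of the product, and the resulting dienolate may shift the double bond towards C5 and erode that stereocentre. Transmetalation may also be slow.
- **Fallback, from 7 back to 9:** the sodium salt of diethyl malonate displaces the triflate by addition–elimination to give diethyl 2-[(5S)-1-(methoxycarbonyl)-5-methyl-2-oxo-1,2,5,6-tetrahydropyridin-4-yl]propanedioate F4. Krapcho dealkoxycarbonylation (LiCl, wet DMSO, heat) returns 9.

**Step 5.**
- **What may go wrong:** facial selectivity may be poor, or the double bond may migrate on the catalyst surface into the C4–C5 position before reduction, which would scramble C5.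
- **Fallback, from 9 back to 10:** conjugate hydride addition with [(Ph3P)CuH]6 in THF, then aqueous NH4Cl. Hydride adds to C4 anti to the methyl and the olefin cannot migrate. This fallback makes no new compound (F0).

**Step 7.**
- **What may go wrong:** the released N,O-dimethylhydroxylamine may add to the vinyl ketone during the quench, and the enone may polymerise in the concentrated one-flask mixture.
- **Fallback, from 12 back to 15:** DIBAL-H at −78 °C gives methyl (3S,4R)-3-methyl-4-(2-oxoethyl)-3,4-dihydro-2H-pyridine-1-carboxylate F5. Addition of 13 gives methyl (3S,4R)-4-(2-hydroxybut-3-en-1-yl)-3-methyl-3,4-dihydro-2H-pyridine-1-carboxylate F6. Dess–Martin oxidation gives 15 without any amine present.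

**Step 11.**
- **What may go wrong:** hydride may approach from the concave face, because the C7 methyl sits on the convex face next to the carbonyl.
- **Fallback, from 18 to 24:** the alcohol formed in that case is (4S,4aR,6S,7R,7aS)-2,4,7-trimethyloctahydro-1H-cyclopenta[c]pyridin-6-ol F7, which already has the target configuration. It is joined to 23 by carbodiimide esterification (EDC, DMAP) with retention, giving 24 directly.

**Step 15.**
- **What may go wrong:** elimination of the activated cyclopentanol, or stalling after the first esterification because the tertiary amine buffers the acid.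
- **Fallback, from 19 to 24:** MsCl and Et3N give (4S,4aR,6R,7R,7aS)-2,4,7-trimethyloctahydro-1H-cyclopenta[c]pyridin-6-yl methanesulfonate F8. Cs2CO3 converts 23 into dicesium (2E,6E)-2,6-dimethylocta-2,6-dienedioate F9. Displacement of F8 by F9 in DMF gives 24 with inversion at C6.

## Further compounds

F1 | step 9 | tert-butyl 4-[(3S,4R)-1-(methoxycarbonyl)-3-methyl-1,2,3,4-tetrahydropyridin-4-yl]-2-methyl-3-oxobutanoate | CC(C(=O)OC(C)(C)C)C(=O)C[C@H]1C=CN(C(=O)OC)C[C@H]1C
F2 | step 9 | 7-tert-butyl 2-methyl (4S,4aR,7aS)-1-acetoxy-4,7-dimethyl-6-oxooctahydro-2H-cyclopenta[c]pyridine-2,7-dicarboxylate | O=C1C[C@H]2[C@H](C(OC(C)=O)N(C(=O)OC)C[C@H]2C)C1(C)C(=O)OC(C)(C)C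
F3 | step 9 | (4S,4aR,7aS)-2-(methoxycarbonyl)-4,7-dimethyl-6-oxooctahydro-1H-cyclopenta[c]pyridine-7-carboxylic acid | O=C1C[C@H]2[C@H](CN(C(=O)OC)C[C@H]2C)C1(C)C(=O)O
F4 | step 4 | diethyl 2-[(5S)-1-(methoxycarbonyl)-5-methyl-2-oxo-1,2,5,6-tetrahydropyridin-4-yl]propanedioate | C[C@@H]1CN(C(=O)OC)C(=O)C=C1C(C(=O)OCC)C(=O)OCC
F0 | step 5 | none | none
F5 | step 7 | methyl (3S,4R)-3-methyl-4-(2-oxoethyl)-3,4-dihydro-2H-pyridine-1-carboxylate | O=CC[C@H]1C=CN(C(=O)OC)C[C@H]1C
F6 | step 7 | methyl (3S,4R)-4-(2-hydroxybut-3-en-1-yl)-3-methyl-3,4-dihydro-2H-pyridine-1-carboxylate | C=CC(O)C[C@H]1C=CN(C(=O)OC)C[C@H]1C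
F7 | step 11 | (4S,4aR,6S,7R,7aS)-2,4,7-trimethyloctahydro-1H-cyclopenta[c]pyridin-6-ol | O[C@H]1C[C@H]2[C@H](CN(C)C[C@H]2C)[C@H]1C
F8 | step 15 | (4S,4aR,6R,7R,7aS)-2,4,7-trimethyloctahydro-1H-cyclopenta[c]pyridin-6-yl methanesulfonate | CS(=O)(=O)O[C@@H]1C[C@H]2[C@H](CN(C)C[C@H]2C)[C@H]1C
F9 | step 15 | dicesium (2E,6E)-2,6-dimethylocta-2,6-dienedioate | C/C(=C\C(=O)[O-])CC/C=C(\C)C(=O)[O-].[Cs+].[Cs+]
A1 | alternative 1 | (2S,3R,4R)-2-{[benzyl(methyl)amino]methyl}-4-[(tert-butyldimethylsilyl)oxy]-3-methylcyclopentan-1-one | CC(C)(C)[Si](C)(C)O[C@@H]1CC(=O)[C@H](CN(C)Cc2ccccc2)[C@H]1C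
A2 | alternative 1 | (4R)-4-[(tert-butyldimethylsilyl)oxy]cyclopent-2-en-1-one | CC(C)(C)[Si](C)(C)O[C@@H]1CC(=O)C=C1
A3 | alternative 1 | N-benzyl-N-methylmethaniminium (cation of the salt) | C=[N+](C)Cc1ccccc1
A4 | alternative 2 | (4aS,7R,7aS)-2,7-dimethyl-4-methylideneoctahydro-6H-cyclopenta[c]pyridin-6-one | O=C1C[C@H]2[C@H](CN(C)CC2=C)[C@H]1C
A5 | alternative 2 | (4S,5R)-4-{[(2-bromoprop-2-en-1-yl)(methyl)amino]methyl}-5-methylcyclopent-2-en-1-one | O=C1C=C[C@H](CN(C)CC(Br)=C)[C@H]1C
A6 | alternative 3 | methyl (4S,7R,7aR)-4,7-dimethyl-6-oxo-1,3,4,6,7,7a-hexahydro-2H-cyclopenta[c]pyridine-2-carboxylate | O=C1C=C2[C@H](CN(C(=O)OC)C[C@H]2C)[C@H]1C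
A7 | alternative 3 | methyl [(2E)-but-2-en-1-yl][(2S)-2-methylbut-3-yn-1-yl]carbamate | C#C[C@H](C)CN(C(=O)OC)C/C=C/C
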